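**Retrosynthetic overview**

- Numbering: C1 is the ring carbon with the tertiary hydroxyl (O1) and the CH2OBz arm (C7); C2 and C5 carry the ring benzoates; C3=C4 is the ring alkene; C6 is the secondary carbinol.
- Feature: O1 on C1 is cis to the free O6 hydroxyl and C7 carries a benzoate. Removing that benzoate gives the spiro-oxirane (C1, C7, O1), and removing the oxirane oxygen gives a C1=C7 methylene alcohol that is epoxidised from the O6 face with VO(acac)2 and TBHP.
- The methylene comes from a C1 ketone (Zn, CH2Br2, TiCl4) flanked by the C2 benzoate and a silylated O6; the ketone comes from the C1 carbinol of a 2,5-di-O-benzoyl cyclohexenetetrol.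
- The four ring oxygens come from (1S,2S)-3-bromocyclohexa-3,5-diene-1,2-diol: epoxidation of C5=C6 directed by the free C1 hydroxyl and benzoate opening at C5 set O6 (cis to O2) and O5 (trans to O6). The bromine, which tells the two alkenes apart, is then removed.
- Ring order: the carbocycle is present from the start; a C5–C6 oxirane is closed in step 4 and opened in step 5; the spiro-oxirane is closed in step 11 and opened in step 12.

Key step: step 11

Remark: 1 is taken as the commercial (1S,2S) enantiomer from microbial oxidation of bromobenzene. Target numbering is used for all intermediates, so that in 1 C1 is the carbinol carbon remote from bromine, C2 the carbinol carbon next to C–Br and C3 the C–Br carbon. Direct benzoylation of 1 is expected to favour the more accessible O1, so the C2 benzoate is installed by way of a temporary O1 silyl ether.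

**Route**

Step 1
Reactants: 1 (1S,2S)-3-bromocyclohexa-3,5-diene-1,2-diol; 2 tert-butyldimethylsilyl chloride
Product: 3 1-O-TBS ether of 1 (silyl on O1, C2 hydroxyl free, O1 and O2 cis)
Conditions: TBSCl (1.05 equiv), imidazole, DMF, −15 °C to 0 °C
Reagents that add atoms: tert-butyldimethylsilyl chloride, CC(C)(C)[Si](C)(C)Cl
Why: Regioselective monosilylation, in which the bulky silyl chloride takes the less hindered C1 hydroxyl remote from bromine and leaves the C2 hydroxyl beside C–Br free; no stereocentre is touched.

Step 2
Reactants: 3 1-O-TBS ether of 1; 4 benzoyl chloride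
Product: 5 2-O-benzoyl-1-O-TBS derivative of 1
Conditions: BzCl, pyridine, DMAP (cat.), CH2Cl2, 0 °C
Reagents that add atoms: benzoyl chloride, O=C(Cl)c1ccccc1
Why: DMAP-catalysed acylation of the only free (secondary allylic) hydroxyl installs the C2 benzoate with retention, and the cold, weakly basic medium avoids elimination to an arene.

Step 3
Reactants: 5 2-O-benzoyl-1-O-TBS derivative of 1
Product: 6 2-O-benzoate of 1 (C1 hydroxyl free, cis to the benzoate)
Conditions: HF·pyridine, pyridine, THF, 0 °C to rt
Reagents that add atoms: none
Why: Fluoride-mediated desilylation under buffered, slightly acidic conditions frees the C1 hydroxyl without the alkoxide that would cause 1,2-benzoyl migration and without the strong acid that would dehydrate the dienol.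

Step 4
Reactants: 6 2-O-benzoate of 1; 7 meta-chloroperoxybenzoic acid
Product: 8 syn-epoxy alcohol (C5–C6 oxirane with its oxygen cis to O1 and O2; C1 hydroxyl free, C2 benzoate, C3(Br)=C4 intact)
Conditions: mCPBA, Na2HPO4, CH2Cl2, 0 °C
Reagents that add atoms: meta-chloroperoxybenzoic acid, OOC(=O)c1cccc(Cl)c1
Why: Henbest hydroxyl-directed peracid epoxidation, in which the allylic C1 hydroxyl hydrogen-bonds to the peracid and delivers oxygen to C5=C6 on its own face, setting C5 and C6 with the oxirane cis to O1 and O2, while the bromine-deactivated C3=C4 alkene does not react.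

Step 5
Reactants: 8 syn-epoxy alcohol; 9 benzoic acid
Product: 10 bromo diol dibenzoate (C1–OH, C2–OBz, C3(Br)=C4, C5–OBz, C6–OH; O1, O2 and O6 cis, O5 trans to them)
Conditions: PhCO2H, Ti(OiPr)4, CH2Cl2, 0 °C to rt; aq. tartaric acid work-up
Reagents that add atoms: benzoic acid, OC(=O)c1ccccc1
Why: Titanium-mediated opening of a 2,3-epoxy alcohol by a carboxylic acid, in which benzoate attacks C5 (remote from the carbinol and also allylic) by SN2 with inversion, setting O5 trans to O6 and leaving O6 cis to O1; the C2 benzoate cannot participate because it lies on the oxirane face.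

Step 6
Reactants: 10 bromo diol dibenzoate
Product: 11 diol dibenzoate (10 without bromine: C1–OH, C2–OBz, C3=C4, C5–OBz, C6–OH)
Conditions: Bu3SnH, AIBN (cat.), toluene, 80 °C
Reagents that add atoms: none
Why: Radical hydrodebromination of the vinyl bromide by the tin hydride chain removes the bromine that differentiated the two alkenes, without touching esters, hydroxyls or stereocentres.

Step 7
Reactants: 11 diol dibenzoate; 2 tert-butyldimethylsilyl chloride
Product: 12 6-O-TBS ether of 11 (C1 hydroxyl free)
Conditions: TBSCl (1.1 equiv), imidazole, DMF, 0 °C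
Reagents that add atoms: tert-butyldimethylsilyl chloride, CC(C)(C)[Si](C)(C)Cl
Why: Site-selective silylation of a cis-1,2-diol, since in the half-chair with both allylic benzoates pseudoequatorial the C6 hydroxyl is equatorial while the C1 hydroxyl is axial and flanked by two cis oxygen substituents, so one equivalent of the bulky silyl chloride should take O6.

Step 8
Reactants: 12 6-O-TBS ether of 11
Product: 13 C1 ketone (C2–OBz, C3=C4, C5–OBz, C6–OTBS; O2 and O6 cis, O5 trans)
Conditions: Dess–Martin periodinane, NaHCO3, CH2Cl2, 0 °C to rt; used crude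
Reagents that add atoms: none
Why: Dess–Martin oxidation of the remaining secondary hydroxyl at neutral pH gives the ketone without the base that would eliminate benzoic acid across C5–C6 and aromatise the ring.

Step 9
Reactants: 13 C1 ketone; 14 dibromomethane
Product: 15 C1-methylene compound with C6–OTBS
Conditions: Zn, CH2Br2, TiCl4, THF, 0 °C (reagent preformed), then 13 in CH2Cl2, 0 °C to rt
Reagents that add atoms: dibromomethane, BrCBr
Why: Lombardo methylenation, whose geminal dizinc–titanium reagent is non-basic and selective for ketones over esters, should convert the enolisable β-acyloxy ketone into the C1=C7 alkene without epimerisation at C2 or C6 and without attack on the benzoates.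

Step 10
Reactants: 15 C1-methylene compound with C6–OTBS
Product: 16 C1-methylene cyclohexene with O2 and O5 benzoates and free C6 hydroxyl
Conditions: HF·pyridine, pyridine, THF, 0 °C to rt
Reagents that add atoms: none
Why: Buffered fluoride cleavage of the secondary silyl ether releases the allylic C6 hydroxyl needed as the directing group, with no alkoxide to move the neighbouring benzoates.

Step 11
Reactants: 16 C1-methylene cyclohexene with free C6 hydroxyl; 17 tert-butyl hydroperoxide
Product: 18 spiro-epoxide (oxirane C1, C7, O1 with O1 cis to the C6 hydroxyl)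
Conditions: VO(acac)2 (5 mol %), TBHP (anhydrous, in decane), CH2Cl2, 0 °C to rt
Reagents that add atoms: tert-butyl hydroperoxide, CC(C)(C)OO
Why: TBHP oxidises VO(acac)2 to an alkylperoxo vanadate of pentavalent vanadium that binds the C6 alkoxide of 16, and the metal-bound peroxide oxygen is then passed in one concerted step to C1=C7. The closest known reaction type is the vanadium-catalysed hydroxyl-directed epoxidation of allylic alcohols, which is established for 2-methylenecycloalkanols. The oxirane closes by intramolecular oxygen-atom transfer through a spiro transition state in which the V–O6–C6–C1 tether holds the peroxide over the alkene, so both C–O bonds form from the O6 face. The new stereocentre C1 is therefore controlled by the C6 carbinol centre and O1 ends cis to O6, whereas an undirected oxidant would approach anti to the allylic oxygens at C2 and C6 and give the C1 epimer. The step needs facial selectivity at C1 and preference for C1=C7 over C3=C4, and both come from the bound C6 hydroxyl, because the ring alkene is only homoallylic to it and is deactivated by two allylic benzoyloxy groups. A(1,3) strain with the methylene hydrogens favours a pseudoaxial C6–O bond, which is the geometry suited to delivery from vanadium.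

Step 12
Reactants: 18 spiro-epoxide; 9 benzoic acid
Product: 19 [(1S,2R,5R,6S)-2,5-bis(benzoyloxy)-1,6-dihydroxycyclohex-3-en-1-yl]methyl benzoate (CNP0128482.1)
Conditions: PhCO2H (3 equiv), PhCO2Cs (0.5 equiv), DMF, 70 °C
Reagents that add atoms: benzoic acid, OC(=O)c1ccccc1
Why: Carboxylate opening of a 1,1-disubstituted epoxide by SN2 attack at the unhindered primary C7 leaves the C1–O1 bond intact, so C1 keeps its configuration as the tertiary alcohol, and the excess benzoic acid protonates the alkoxide at once and suppresses benzoyl migration.

**Compound list**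

1 | (1S,2S)-3-bromocyclohexa-3,5-diene-1,2-diol | O[C@@H]1[C@H](O)C(Br)=CC=C1 | starting material
2 | tert-butyldimethylsilyl chloride | CC(C)(C)[Si](C)(C)Cl | starting material
3 | 1-O-TBS ether of 1 | CC(C)(C)[Si](C)(C)O[C@@H]1[C@H](O)C(Br)=CC=C1 | intermediate
4 | benzoyl chloride | O=C(Cl)c1ccccc1 | starting material
5 | 2-O-benzoyl-1-O-TBS derivative of 1 | CC(C)(C)[Si](C)(C)O[C@@H]1[C@H](OC(=O)c2ccccc2)C(Br)=CC=C1 | intermediate
6 | 2-O-benzoate of 1 with free C1 hydroxyl | O[C@@H]1[C@H](OC(=O)c2ccccc2)C(Br)=CC=C1 | intermediate
7 | meta-chloroperoxybenzoic acid | OOC(=O)c1cccc(Cl)c1 | starting material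
8 | syn-epoxy alcohol (C5–C6 oxirane cis to O1 and O2) | O[C@@H]1[C@H](OC(=O)c3ccccc3)C(Br)=C[C@@H]2O[C@H]12 | intermediate
9 | benzoic acid | OC(=O)c1ccccc1 | starting material
10 | bromo diol dibenzoate (O1, O2, O6 cis; O5 trans) | O[C@@H]1[C@H](OC(=O)c2ccccc2)C(Br)=C[C@@H](OC(=O)c2ccccc2)[C@@H]1O | intermediate
11 | diol dibenzoate (debrominated 10) | O[C@@H]1[C@H](OC(=O)c2ccccc2)C=C[C@@H](OC(=O)c2ccccc2)[C@@H]1O | intermediate
12 | 6-O-TBS ether of 11 | O[C@@H]1[C@H](OC(=O)c2ccccc2)C=C[C@@H](OC(=O)c2ccccc2)[C@@H]1O[Si](C)(C)C(C)(C)C | intermediate
13 | C1 ketone with C2 and C5 benzoates and C6–OTBS | O=C1[C@H](OC(=O)c2ccccc2)C=C[C@@H](OC(=O)c2ccccc2)[C@@H]1O[Si](C)(C)C(C)(C)C | intermediate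
14 | dibromomethane | BrCBr | starting material
15 | C1-methylene compound with C6–OTBS | C=C1[C@H](OC(=O)c2ccccc2)C=C[C@@H](OC(=O)c2ccccc2)[C@@H]1O[Si](C)(C)C(C)(C)C | intermediate
16 | C1-methylene cyclohexene with O2 and O5 benzoates and free C6 hydroxyl | C=C1[C@H](OC(=O)c2ccccc2)C=C[C@@H](OC(=O)c2ccccc2)[C@@H]1O | intermediate
17 | tert-butyl hydroperoxide | CC(C)(C)OO | starting material
18 | spiro-epoxide with oxirane oxygen cis to the C6 hydroxyl | C1O[C@@]12[C@H](OC(=O)c3ccccc3)C=C[C@@H](OC(=O)c3ccccc3)[C@@H]2O | intermediate
19 | [(1S,2R,5R,6S)-2,5-bis(benzoyloxy)-1,6-dihydroxycyclohex-3-en-1-yl]methyl benzoate | O=C(OC[C@@]1(O)[C@H](OC(=O)c2ccccc2)C=C[C@@H](OC(=O)c2ccccc2)[C@@H]1O)c1ccccc1 | target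

Total step count: 12. Longest linear sequence: 12 steps (1 to 19).

**Steps most likely to fail**

Step 11. The cis C2 benzoate crowds the hydroxyl face, so oxygen delivery may be slow or lose facial selectivity, and the allylic alcohol may be oxidised in competition. The fallback sets out from 16 and relies on steric approach in place of coordination. NBS in aqueous THF at 0 °C should place bromine on the open face of C1=C7, anti to O2 and O6. Water then attacks the tertiary C1 from the O6 face (participation by the C2 benzoate carbonyl would deliver oxygen to the same face), giving the bromohydrin F1. Ag2O in THF closes the oxirane by attack of O1 on C7 without touching C1, and the route is rejoined at 18.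

Step 7. Silylation may go to O1 or to both hydroxyls if the conformational bias is weaker than assumed. The fallback sets out from 8 and masks O1 before O6 exists. Levulinic acid, DCC and DMAP give the O1 levulinate of the epoxy alcohol F2. PhCO2H with PhCO2Cs in DMF opens the vinyl oxirane at the allylic C5 to the levulinate hydroxy dibenzoate F3, in which O6 is the only free hydroxyl. TBSCl and imidazole give its 6-O-TBS ether F4, and Bu3SnH with AIBN gives the debrominated levulinate F5. N2H4·AcOH in pyridine/AcOH removes the levulinate in the presence of benzoates and silyl ether, and the route is rejoined at 12.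

Step 9. Ketone 13 may lose benzoic acid across C5–C6 and aromatise, or the hindered carbonyl may be methylenated incompletely under the Lewis-acidic conditions. The fallback sets out from 13 and builds the alkene in two stages by Peterson olefination. Me3SiCH2Li with CeCl3 in THF at −78 °C adds the weakly basic organocerium to the ketone and should leave the benzoates, giving the β-hydroxysilane F6 (either C1 epimer serves). BF3·OEt2 in CH2Cl2 at 0 °C then effects the elimination, and the route is rejoined at 15.

**Further compounds**

F1 | step 11 | bromohydrin (C1–OH cis to O6, C7–Br) | BrC[C@@]1(O)[C@H](OC(=O)c2ccccc2)C=C[C@@H](OC(=O)c2ccccc2)[C@@H]1O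
F2 | step 7 | O1 levulinate of the epoxy alcohol | CC(=O)CCC(=O)O[C@@H]1[C@H](OC(=O)c3ccccc3)C(Br)=C[C@@H]2O[C@H]12
F3 | step 7 | levulinate hydroxy dibenzoate (bromo) | CC(=O)CCC(=O)O[C@@H]1[C@H](OC(=O)c2ccccc2)C(Br)=C[C@@H](OC(=O)c2ccccc2)[C@@H]1O
F4 | step 7 | 6-O-TBS ether of F3 | CC(=O)CCC(=O)O[C@@H]1[C@H](OC(=O)c2ccccc2)C(Br)=C[C@@H](OC(=O)c2ccccc2)[C@@H]1O[Si](C)(C)C(C)(C)C
F5 | step 7 | debrominated levulinate | CC(=O)CCC(=O)O[C@@H]1[C@H](OC(=O)c2ccccc2)C=C[C@@H](OC(=O)c2ccccc2)[C@@H]1O[Si](C)(C)C(C)(C)C
F6 | step 9 | β-hydroxysilane at C1 | C[Si](C)(C)C[C@@]1(O)[C@H](OC(=O)c2ccccc2)C=C[C@@H](OC(=O)c2ccccc2)[C@@H]1O[Si](C)(C)C(C)(C)C
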